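The readings were computed for substances that don't exist, and the scatter is random.

The blue run levels off with target reading 56.2% of the starting material and other conformer together, and the ochre run, charged with more other conformer, levels off at 53.4%, lower than blue.

all flasks: starting material 0.25 M

| charge | other conformer | protic impurity | remark | time |
|---|---|---|---|---|
| blue | 0.72 equiv | 5 mM | run made earlier |  |
| ochre | 0.81 equiv | 5 mM | run made earlier |  |
| Monday's | 0.500 equiv | 5.00 mM |  | 10 min |
| Saturday's | 0.600 equiv | 5.00 mM |  | 10 min |

| run | time / min | target / % |
|---|---|---|
| blue | 2.50 | 39.1 |
| blue | 5.00 | 51.7 |
| blue | 8.00 | 56.1 |
| blue | 10.0 | 56.3 |
| ochre | 2.50 | 37.6 |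
| ochre | 5.00 | 48.0 |
| ochre | 8.00 | 53.8 |
| ochre | 10.0 | 52.9 |

(each reading ± 0.5 percentage points)

- the numbers in the tables scatter by 0.5 percentage points (one standard deviation)

1. which of the two there is more of at the end, Monday's (isomer of the product / target)
2. which of the two there is more of at the end, Saturday's (isomer of the product / target)
3. target at the end, in percent of the starting material and other conformer together charged, Monday's
4. target at the end, in percent of the starting material and other conformer together charged, Saturday's

Multiplied by the total charge, one plus the equivalents of other conformer, these plateaus give 0.967 for blue and 0.966 for ochre, nearly equal. Their mean, 0.966, a reading with the scatter of these two runs, is taken as the target formed per equivalent of starting material charged, here called the yield on starting material.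

Now the question turned round. For isomer of the product to exceed target, target would have to stand below half of the charge. That asks for a yield on starting material below 0.750 in Monday's flask and 0.800 in Saturday's, and the runs show more than either.

Dividing the yield by each total charge, my own reckoning gives 64.4% for Monday's and 60.4% for Saturday's. These figures assume a plateau, so the blue plateau goes back into its own curve. Target stands 17 percentage points below it at 2.50 min and 4.5 points below it at 5.00 min. The same shrinkage twice more leaves 0.31 points at 10.0 min, less than the scatter of 0.5 points, so the figures stand.

The forecast names target for Monday's and target for Saturday's, with 64.5% and 60.5%, close to my figures but not identical, on the ground that “the target seems to come essentially only from the starting material”.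

Monday's flask ends at 64.3% target and Saturday's at 60.4%.

    starting material ⇌ other conformer (K = 0.221, k = 0.00889 min⁻¹)
    starting material → target (k = 0.464 min⁻¹)
    other conformer → isomer of the product (k = 1.68 min⁻¹)
    starting material + protic impurity → quenched substrate (k = 45.6 M⁻¹ min⁻¹)
    2 other conformer → self-condensation product (k = 0.0349 M⁻¹ min⁻¹)

Monday's flask holds 33.7% isomer of the product at the end, less than its target. Its result, multiplied back by its total charge, returns a yield on starting material of 0.965. In the neighbour charged with 1.20 equiv of other conformer, the mark of 1.10 lies above the yield, and the yield gives 43.9% target. That flask holds 44.6% target against 53.8% isomer of the product.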